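**Plan**

Numbering (prostanoid): C1 ester carbon, C5 and C7 CHOAc, C6 ring OCH, C8 ring-fusion CH, C9 C=O, C10 CCl, C11 =CH, C12 quaternary C–O, C13 CH2, C14=C15 Z.
Enabling feature: in the oxolane (O, C6, C7, C8, C12), C13 on C12 and C5 on C6 are cis and C5 bears oxygen. Rejoining C14 to C5 as a ketone therefore gives an 8-oxabicyclo[3.2.1]oct-6-en-3-one, whose diene half is a flat cyclopenta[b]furan already holding O and C6–C12.
Cuts, in retrosynthetic order: C10–Cl and C10=C11; C14=C15 (Wittig); C7–O and C8–H (hydroboration); C5–O back to C5–C14 (Baeyer–Villiger); C12–C13 and C5–C6 together ((4+3)); O–C6 and C7–C8 (Feist–Benary); C13–C14 (chloromethyl anion on caprolactone).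
Forward: the furan is annulated onto cyclopentanedione and the seven-membered ring is closed across it. Oxygen insertion and reduction unzip that ring to a cis-2,5-disubstituted dihydrofuran, then C7/C8, the Z chain, C1 and the chloroenone are completed.
Stereochemistry: C9 (transfer hydrogenation) steers the furan face (C12, C6) and, with cis-fusion strain, the hydroboration face (C7, C8). C5 comes from the compact mode, is carried with retention through oxygen insertion and is inverted by Mitsunobu; C9 is erased at the end.

Key step: step 6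

Remark: "up" means the oxolane face that carries C13 and C5. Chloroketone 27 is carried as a mixture of C10 epimers because C10 becomes sp2 in the last step.

**Route**

Step 1
Reactants: 1 cyclopentane-1,3-dione; 2 chloroacetaldehyde (50 wt % in water)
Product: 4 5,6-dihydro-4H-cyclopenta[b]furan-4-one, via 3-hydroxy-2,3,5,6-tetrahydro-4H-cyclopenta[b]furan-4-one 3 (not isolated)
Conditions: NaHCO3, H2O, 0 °C → rt; then H2SO4 (cat., pH 1), EtOAc, rt
Reagents that add atoms: none
Why: Feist–Benary furan synthesis, in which the dione carbon (C8) adds to the aldehyde, the enol oxygen displaces chloride, and acid dehydrates 3 to the aromatic furan, as is routine for cyclohexane-1,3-dione.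

Step 2
Reactants: 4 5,6-dihydro-4H-cyclopenta[b]furan-4-one
Product: 5 (R)-5,6-dihydro-4H-cyclopenta[b]furan-4-ol
Conditions: RuCl(p-cymene)[(R,R)-TsDPEN] (1 mol %), HCO2H/Et3N 5:2, 30 °C
Reagents that add atoms: none
Why: Noyori-type asymmetric transfer hydrogenation of an aryl-fused cyclopentanone, in which the (R,R) catalyst should recognise the furan as the aryl flank and give the R carbinol (C9), the sense known for 1-indanone.

Step 3
Reactants: 5 (R)-5,6-dihydro-4H-cyclopenta[b]furan-4-ol
Product: 6 (R)-4-(tert-butyldimethylsilyloxy)-5,6-dihydro-4H-cyclopenta[b]furan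
Conditions: TBSCl, imidazole, DMF, rt
Reagents that add atoms: tert-butyldimethylsilyl chloride, CC(C)(C)[Si](C)(C)Cl
Why: Standard silylation under non-acidic conditions protects the ionisable furyl carbinol and installs the bulky group that later shields one face of the flat bicycle.

Step 4
Reactants: 7 ε-caprolactone
Product: 8 1-chloro-7-hydroxyheptan-2-one
Conditions: ClCH2I, MeLi·LiBr, THF/Et2O, −78 °C (carbenoid generated in the presence of 7); AcOH, −78 °C
Reagents that add atoms: chloroiodomethane, ClCI
Why: Chloromethyllithium homologation of an ester, in which the chlorine-stabilised tetrahedral adduct should survive at −78 °C until the acid quench, so only one C1 unit (C13) is added.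

Step 5
Reactants: 8 1-chloro-7-hydroxyheptan-2-one
Product: 9 1-chloro-7-(tert-butyldimethylsilyloxy)heptan-2-one
Conditions: TBSOTf, 2,6-lutidine, CH2Cl2, −78 °C
Reagents that add atoms: tert-butyldimethylsilyl triflate, CC(C)(C)[Si](C)(C)OS(=O)(=O)C(F)(F)F
Why: Silylation with a hindered, non-nucleophilic base avoids displacement of the reactive α-chloride that imidazole or DMAP could cause.

Step 6
Reactants: 6 (R)-4-(tert-butyldimethylsilyloxy)-5,6-dihydro-4H-cyclopenta[b]furan; 9 1-chloro-7-(tert-butyldimethylsilyloxy)heptan-2-one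
Product: 11 tricyclic (4+3) adduct (cyclopentane-fused 8-oxabicyclo[3.2.1]oct-6-en-3-one; C14 ketone; bridgeheads C12 and C6; C7=C8; C9 OTBS anti to the C13–C14–C5 bridge; 4-(TBSO)butyl chain equatorial on C5), via (Z)-2-oxidoallyl cation C13–C14–C5 10 (not isolated)
Conditions: Et3N (3 equiv), CF3CH2OH, 0 °C → rt, 9 (2.5 equiv) added slowly to 6; then stirred with the amine until the C5 epimers converge
Reagents that add atoms: none
Why: Et3N reversibly enolises 9 at C5, and in the ionising, weakly nucleophilic alcohol the enolate loses chloride to give the W-shaped oxidoallyl cation 10, which the electron-rich furan traps in a concerted-asynchronous or rapid stepwise [4π+2π] process that forms C5–C6 and C12–C13. The closest known reaction is the (4+3) cycloaddition of furans with oxyallyl cations generated from α-chloroketones by amine base in trifluoroethanol. The one new ring, the seven-membered carbocycle C12–C13–C14–C5–C6–C7=C8, closes by intermolecular suprafacial addition of the three-carbon cation across both furan α-carbons, which turns the furan oxygen into the one-atom bridge. C12 and C6 are set together by the furan face attacked, and the C9 silyloxy group next to C8 should leave only the opposite face open; C5 is set by the compact approach of the W cation, which places the chain equatorial, and the enolisable C5–H should let the amine funnel any axial epimer to this more stable isomer. The step also needs regiocontrol, which the substrate should supply: the unsubstituted, most nucleophilic furan carbon C6 bonds to the substituted terminus C5, and the small CH2 terminus C13 closes on the alkylated C12, so no vicinal quaternary–tertiary pair is built. Slow addition of excess 9 keeps the furan in excess over the cation and should limit solvent capture and Favorskii collapse.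

Step 7
Reactants: 11 tricyclic (4+3) adduct
Product: 12 bridged seven-membered lactone C14(=O)–O–C5 (5S; otherwise as 11)
Conditions: Me3SiOOSiMe3, TMSOTf (10 mol %), 4 Å MS, CH2Cl2, −40 °C
Reagents that add atoms: bis(trimethylsilyl) peroxide, C[Si](C)(C)OO[Si](C)(C)C
Why: Baeyer–Villiger oxidation with a silyl peroxide that attacks only the activated carbonyl and should spare C7=C8 (shielded on both faces and deactivated by three allylic C–O bonds), in which secondary C5 migrates in preference to primary C13 with retention and gives 5S.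

Step 8
Reactants: 12 bridged lactone
Product: 13 diol 6a-(2-hydroxyethyl)-2-[(1S)-1-hydroxy-5-(TBSO)pentyl]-4-(TBSO)-4,5,6,6a-tetrahydro-2H-cyclopenta[b]furan (C2 and C6a chains cis; C4 OTBS on the other face)
Conditions: LiBH4, THF, 0 °C → rt
Reagents that add atoms: none
Why: Borohydride reduction of a lactone to the diol unzips the bridge without touching the silyl ethers, the alkene or any stereocentre.

Step 9
Reactants: 13 diol
Product: 14 C14 triethylsilyl ether of 13 (5S-OH free)
Conditions: TESCl (1.05 equiv), imidazole, CH2Cl2, −20 °C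
Reagents that add atoms: chlorotriethylsilane, CC[Si](Cl)(CC)CC
Why: Rate-controlled silylation should select the unhindered primary C14 hydroxyl over the secondary, α-branched C5 hydroxyl.

Step 10
Reactants: 14 C14 TES ether (5S-OH)
Product: 15 (5R)-acetate of the C14 TES ether
Conditions: PPh3, DIAD, AcOH, toluene, 0 °C → rt
Reagents that add atoms: acetic acid, CC(=O)O
Why: Mitsunobu reaction, in which acetate displaces the oxyphosphonium group by SN2 and inverts C5 from S to R, a transformation well precedented for carbinols flanking oxolane rings.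

Step 11
Reactants: 15 (5R)-acetate
Product: 17 C7 alcohol (cis-fused hexahydro-2H-cyclopenta[b]furan-3-ol; 7-OH, H8, the C13 chain and the C5 chain all up; C9 OTBS down), via C7 alkylborane 16 (not isolated)
Conditions: BH3·THF, THF, 0 °C → rt; then 30 % H2O2, aq NaOAc, 0 °C
Reagents that add atoms: hydrogen peroxide, OO (oxygen on C7); borane, B (boron of 16 only)
Why: Hydroboration–oxidation places boron on the less substituted C7 and hydrogen on C8 in a syn addition that should occur on the convex up face, because only that face gives a cis-fused bicyclo[3.3.0] skeleton and the other is covered by the C9 OTBS group; retentive oxidation then gives 7S and 8R.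

Step 12
Reactants: 17 C7 alcohol
Product: 18 5,7-diacetate (C14 OTES; C1 and C9 OTBS)
Conditions: Ac2O, pyridine, DMAP (cat.), CH2Cl2, rt
Reagents that add atoms: acetic anhydride, CC(=O)OC(C)=O
Why: Exhaustive acetylation caps C7 and also repairs any C5/C7 acyl migration or partial acetate loss from step 11, since both positions end as acetates.

Step 13
Reactants: 18 5,7-diacetate
Product: 19 C14 aldehyde
Conditions: (COCl)2, DMSO, CH2Cl2, −78 → −40 °C; Et3N, −78 → 0 °C
Reagents that add atoms: none
Why: Direct Swern oxidation of a primary triethylsilyl ether, in which the activated sulfonium reagent exchanges with the labile TES ether but not with TBS ethers, delivers the aldehyde without an acidic deprotection.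

Step 14
Reactants: 19 C14 aldehyde; 20 hexyltriphenylphosphonium bromide
Product: 22 (14Z)-alkene (5,7-diacetate; C1 and C9 OTBS), via hexylidenetriphenylphosphorane 21 (not isolated)
Conditions: 20, NaHMDS, THF, 0 °C; then 19, −78 → −20 °C
Reagents that add atoms: none
Why: Lithium-free Wittig olefination with a non-stabilised ylide proceeds under kinetic control to the Z alkene, and at low temperature the aldehyde should react far faster than the acetates or the acidic C13–H.

Step 15
Reactants: 22 (14Z)-alkene bis-TBS ether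
Product: 23 C1,C9-diol
Conditions: HF·pyridine, pyridine, THF, 0 °C → rt
Reagents that add atoms: none
Why: Buffered acidic fluoride removes both TBS groups in one operation without the acetate migration or hydrolysis that basic fluoride could cause.

Step 16
Reactants: 23 C1,C9-diol
Product: 24 9-oxo C1 carboxylic acid
Conditions: Jones reagent (CrO3, aq H2SO4), acetone, −10 °C
Reagents that add atoms: water, O
Why: Jones oxidation takes the primary alcohol to the acid and the secondary alcohol to the ketone together under acidic conditions that spare the β-acetoxy ketone and the Z alkene, and C8 stays put because only the cis fusion is low in energy.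

Step 17
Reactants: 24 9-oxo C1 acid
Product: 25 methyl ester 9-ketone (the 10-deschloro-10,11-dihydro target)
Conditions: TMSCHN2, toluene/MeOH 4:1, 0 °C
Reagents that add atoms: trimethylsilyldiazomethane, C[Si](C)(C)C=[N+]=[N-]
Why: Diazoalkane esterification is base-free, so neither β-leaving group of the ketone (C7 OAc, C12–O) is put at risk.

Step 18
Reactants: 25 methyl ester 9-ketone
Product: 27 10-chloro-9-ketone (C10 epimers), via C9=C10 trimethylsilyl enol ether 26 (not isolated)
Conditions: TMSCl, then LiHMDS (1.1 equiv), THF, −78 °C; crude 26, NCS, THF, −78 → 0 °C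
Reagents that add atoms: chlorotrimethylsilane, C[Si](C)(C)Cl (silicon of 26 only); N-chlorosuccinimide, O=C1CCC(=O)N1Cl
Why: Kinetic enolisation with internal silyl quench should remove a free C10 proton rather than C8–H, which is wedged between the cis C7 acetate and the C13 chain, and the enol silane is chlorinated by NCS much faster than the isolated Z alkene.

Step 19
Reactants: 27 10-chloro-9-ketone
Product: 29 CNP0318775.1 (5R,6S,7S,8S,12R,14Z), via 10-chloro C9=C10 trimethylsilyl enol ether 28 (not isolated)
Conditions: TMSOTf, Et3N, CH2Cl2, 0 °C; crude 28, Pd(OAc)2 (1.1 equiv), MeCN, rt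
Reagents that add atoms: trimethylsilyl triflate, C[Si](C)(C)OS(=O)(=O)C(F)(F)F (silicon of 28 only)
Why: Soft enolisation should go to the chlorine-acidified C10–H, and Saegusa–Ito oxidation (C10 palladium enolate, then β-hydride loss from C11) should give the 2-chloroenone under near-neutral conditions that the β-acetoxy enone tolerates.

**Compound list**

1 | cyclopentane-1,3-dione | O=C1CCC(=O)C1 | starting material
2 | chloroacetaldehyde | ClCC=O | starting material
3 | 3-hydroxy-2,3,5,6-tetrahydro-4H-cyclopenta[b]furan-4-one | O=C1CCC2=C1C(O)CO2 | intermediate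
4 | 5,6-dihydro-4H-cyclopenta[b]furan-4-one | O=C1CCc2occc12 | intermediate
5 | (R)-5,6-dihydro-4H-cyclopenta[b]furan-4-ol | O[C@@H]1CCc2occc12 | intermediate
6 | (R)-4-(tert-butyldimethylsilyloxy)-5,6-dihydro-4H-cyclopenta[b]furan | CC(C)(C)[Si](C)(C)O[C@@H]1CCc2occc12 | intermediate
7 | ε-caprolactone | O=C1CCCCCO1 | starting material
8 | 1-chloro-7-hydroxyheptan-2-one | OCCCCCC(=O)CCl | intermediate
9 | 1-chloro-7-(tert-butyldimethylsilyloxy)heptan-2-one | ClCC(=O)CCCCCO[Si](C)(C)C(C)(C)C | intermediate
10 | (Z)-2-oxidoallyl cation C13–C14–C5 with the 4-(TBSO)butyl chain on C5 | [CH2+]/C([O-])=C/CCCCO[Si](C)(C)C(C)(C)C | intermediate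
11 | tricyclic (4+3) adduct, chain equatorial on C5, C9 OTBS anti to the bridge | O=C1C[C@]23CC[C@@H](O[Si](C)(C)C(C)(C)C)C2=C[C@@H](O3)[C@@H]1CCCCO[Si](C)(C)C(C)(C)C | intermediate
12 | bridged lactone C14(=O)–O–C5 (5S) | O=C1C[C@]23CC[C@@H](O[Si](C)(C)C(C)(C)C)C2=C[C@@H](O3)[C@H](CCCCO[Si](C)(C)C(C)(C)C)O1 | intermediate
13 | C14,C5-diol (5S) | OCC[C@]12CC[C@@H](O[Si](C)(C)C(C)(C)C)C1=C[C@@H](O2)[C@H](CCCCO[Si](C)(C)C(C)(C)C)O | intermediate
14 | C14 TES ether, 5S-OH | CC[Si](CC)(CC)OCC[C@]12CC[C@@H](O[Si](C)(C)C(C)(C)C)C1=C[C@@H](O2)[C@H](CCCCO[Si](C)(C)C(C)(C)C)O | intermediate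
15 | C14 TES ether, (5R)-acetate | CC[Si](CC)(CC)OCC[C@]12CC[C@@H](O[Si](C)(C)C(C)(C)C)C1=C[C@@H](O2)[C@@H](CCCCO[Si](C)(C)C(C)(C)C)OC(C)=O | intermediate
16 | C7 alkylborane | CC[Si](CC)(CC)OCC[C@]12CC[C@@H](O[Si](C)(C)C(C)(C)C)[C@H]1[C@H](B)[C@H]([C@@H](CCCCO[Si](C)(C)C(C)(C)C)OC(C)=O)O2 | intermediate
17 | C7 alcohol, cis-fused | CC[Si](CC)(CC)OCC[C@]12CC[C@@H](O[Si](C)(C)C(C)(C)C)[C@H]1[C@H](O)[C@H]([C@@H](CCCCO[Si](C)(C)C(C)(C)C)OC(C)=O)O2 | intermediate
18 | 5,7-diacetate | CC[Si](CC)(CC)OCC[C@]12CC[C@@H](O[Si](C)(C)C(C)(C)C)[C@H]1[C@H](OC(C)=O)[C@H]([C@@H](CCCCO[Si](C)(C)C(C)(C)C)OC(C)=O)O2 | intermediate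
19 | C14 aldehyde | O=CC[C@]12CC[C@@H](O[Si](C)(C)C(C)(C)C)[C@H]1[C@H](OC(C)=O)[C@H]([C@@H](CCCCO[Si](C)(C)C(C)(C)C)OC(C)=O)O2 | intermediate
20 | hexyltriphenylphosphonium bromide | [Br-].CCCCCC[P+](c1ccccc1)(c1ccccc1)c1ccccc1 | starting material
21 | hexylidenetriphenylphosphorane | CCCCCC=P(c1ccccc1)(c1ccccc1)c1ccccc1 | intermediate
22 | (14Z)-alkene, C1 and C9 OTBS | CCCCC/C=C\C[C@]12CC[C@@H](O[Si](C)(C)C(C)(C)C)[C@H]1[C@H](OC(C)=O)[C@H]([C@@H](CCCCO[Si](C)(C)C(C)(C)C)OC(C)=O)O2 | intermediate
23 | C1,C9-diol | CCCCC/C=C\C[C@]12CC[C@@H](O)[C@H]1[C@H](OC(C)=O)[C@H]([C@@H](CCCCO)OC(C)=O)O2 | intermediate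
24 | 9-oxo C1 acid | CCCCC/C=C\C[C@]12CCC(=O)[C@H]1[C@H](OC(C)=O)[C@H]([C@@H](CCCC(=O)O)OC(C)=O)O2 | intermediate
25 | methyl ester 9-ketone | CCCCC/C=C\C[C@]12CCC(=O)[C@H]1[C@H](OC(C)=O)[C@H]([C@@H](CCCC(=O)OC)OC(C)=O)O2 | intermediate
26 | C9=C10 TMS enol ether | CCCCC/C=C\C[C@]12CC=C(O[Si](C)(C)C)[C@H]1[C@H](OC(C)=O)[C@H]([C@@H](CCCC(=O)OC)OC(C)=O)O2 | intermediate
27 | 10-chloro-9-ketone (C10 epimers) | CCCCC/C=C\C[C@]12CC(Cl)C(=O)[C@H]1[C@H](OC(C)=O)[C@H]([C@@H](CCCC(=O)OC)OC(C)=O)O2 | intermediate
28 | 10-chloro C9=C10 TMS enol ether | CCCCC/C=C\C[C@]12CC(Cl)=C(O[Si](C)(C)C)[C@H]1[C@H](OC(C)=O)[C@H]([C@@H](CCCC(=O)OC)OC(C)=O)O2 | intermediate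
29 | CNP0318775.1 | CCCCC/C=C\C[C@]12C=C(Cl)C(=O)[C@H]1[C@H](OC(C)=O)[C@H]([C@@H](CCCC(=O)OC)OC(C)=O)O2 | target

**Counts and risks**

Total step count: 19.
Longest linear sequence: 17 (steps 1–3 and 6–19).

Steps most likely to fail:

**Step 6.** The mono-alkyl oxyallyl cation is only weakly stabilised. It may be captured by the solvent or collapse along the Favorskii path before the hindered ring-fused furan traps it, and regio- or facial selectivity may erode.

The fallback sets out from 6 and returns at 11; it moves the C4–C5 bond formation to after the cycloaddition.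
- 6 is combined with 1,1,3-trichloroacetone (Et3N, CF3CH2OH). Its chlorine-stabilised, symmetrical 1,3-dichloro-2-oxidoallyl cation is longer-lived and poses no regiochemical choice, and should give the 5,13-dichloro cycloadduct F1.
- Zinc–copper couple in NH4Cl/MeOH removes both chlorines to give the chain-free tricyclic ketone F2.
- Kinetic deprotonation (LDA, THF, −78 °C) on the side away from quaternary C12, followed by alkylation with tert-butyl(4-iodobutoxy)dimethylsilane (DMPU), should first give the axial C5 epimer of 11 F3. DBU then equilibrates this to 11.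

**Step 11.** Both faces of C7=C8 are flanked, so hydroboration may be slow or face-unselective. Acetate reduction or fragmentation of the β-alkoxyborane could then overtake it.

The fallback sets out from 15 and returns at 18; it ties the reagent to the up face.
- DIBAL-H (CH2Cl2, −78 °C) cleaves the acetate to the (5R)-alcohol F4.
- Chlorodimethylsilane/Et3N gives the C5 dimethylsilyl ether F5.
- Karstedt catalyst (toluene, 60 °C) effects intramolecular syn hydrosilylation in the 5-exo mode. Silicon goes to C7 and hydrogen to C8 from the face of the tether, giving the cis-fused 1,2-oxasilolane F6.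
- Fluoride-free Tamao oxidation (H2O2, KHCO3, THF/MeOH) gives the 5,7-diol F7 with retention.
- Ac2O/pyridine/DMAP converts F7 into 18.

**Step 19.** Palladation of the tetrasubstituted chloro enol silane may be sluggish. Protodesilylation back to the chloroketone may compete, and the C7 acetate may be lost during long reaction times.

The fallback sets out from 27 (through 28, made as in step 19) and returns at 29; it replaces the palladium step with a selenoxide syn elimination.
- 28 is treated with PhSeCl (CH2Cl2, −78 °C) to give the 10-chloro-10-(phenylselanyl) ketone F8.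
- 30 % H2O2 (CH2Cl2, 0 °C) oxidises it to the selenoxide F9.
- F9 can eliminate only toward C11–H and should give 29 below room temperature.

**Further compounds**

F1 | step 6 | 5,13-dichloro cycloadduct | O=C1C(Cl)[C@]23CC[C@@H](O[Si](C)(C)C(C)(C)C)C2=C[C@@H](O3)C1Cl
F2 | step 6 | chain-free tricyclic ketone | O=C1C[C@]23CC[C@@H](O[Si](C)(C)C(C)(C)C)C2=C[C@@H](O3)C1
F3 | step 6 | axial C5 epimer of 11 | O=C1C[C@]23CC[C@@H](O[Si](C)(C)C(C)(C)C)C2=C[C@@H](O3)[C@H]1CCCCO[Si](C)(C)C(C)(C)C
F4 | step 11 | (5R)-alcohol | CC[Si](CC)(CC)OCC[C@]12CC[C@@H](O[Si](C)(C)C(C)(C)C)C1=C[C@@H](O2)[C@@H](CCCCO[Si](C)(C)C(C)(C)C)O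
F5 | step 11 | C5 dimethylsilyl ether | CC[Si](CC)(CC)OCC[C@]12CC[C@@H](O[Si](C)(C)C(C)(C)C)C1=C[C@@H](O2)[C@@H](CCCCO[Si](C)(C)C(C)(C)C)O[SiH](C)C
F6 | step 11 | cis-fused 1,2-oxasilolane | CC[Si](CC)(CC)OCC[C@]12CC[C@@H](O[Si](C)(C)C(C)(C)C)[C@H]1[C@H]3[C@H]([C@@H](CCCCO[Si](C)(C)C(C)(C)C)O[Si]3(C)C)O2
F7 | step 11 | 5,7-diol | CC[Si](CC)(CC)OCC[C@]12CC[C@@H](O[Si](C)(C)C(C)(C)C)[C@H]1[C@H](O)[C@H]([C@@H](CCCCO[Si](C)(C)C(C)(C)C)O)O2
F8 | step 19 | 10-chloro-10-(phenylselanyl) ketone | CCCCC/C=C\C[C@]12CC(Cl)([Se]c3ccccc3)C(=O)[C@H]1[C@H](OC(C)=O)[C@H]([C@@H](CCCC(=O)OC)OC(C)=O)O2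
F9 | step 19 | selenoxide | CCCCC/C=C\C[C@]12CC(Cl)([Se](=O)c3ccccc3)C(=O)[C@H]1[C@H](OC(C)=O)[C@H]([C@@H](CCCC(=O)OC)OC(C)=O)O2
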